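The 1,2-dioxane ring (O1, O2, C3–C6) is made from a carbocycle: C3, C4, C5 and C6 are first joined as a cyclobutanol, and a Co(acac)2/O2 oxidative ring expansion inserts dioxygen into its C3–C6 bond, the bond between the carbinol carbon and the fully substituted C6, to give the 1,2-dioxan-3-ol in one operation. The precursor is a 2,2,4-trisubstituted cyclobutanol whose C4 centre is set by a RAMP-hydrazone ethylation; C3 is then relayed from C4 by axial attack of a silyl ketene acetal on the peroxycarbenium ion. C6 forms without facial control, so its epimers are parted at the ester stage. The side-chain centres come from catalytic ethyl and methyl transfers linked by a Johnson–Claisen rearrangement.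

Key step: step 11

Remark: target atom numbers are used for all intermediates (ring O1, O2, C3 to C6; chain C7 to C14, with the methyl group on C8 and the chain ethyl group on C10). Assumed ligand senses: the (1S,2S) bis-triflamide/Ti(OiPr)4 catalyst adds ethyl to the Re face of the enal, and (S,R)-Josiphos/CuBr adds methyl to the Si face of the enone β-carbon; where a sense is the reverse, the mirror-image ligand is taken.

Step 1
Reactants: 1 (2E)-pent-2-enal
Product: 2 (3R,4E)-hept-4-en-3-ol
Conditions: Et2Zn, Ti(OiPr)4, (1S,2S)-N,N'-cyclohexane-1,2-diylbis(trifluoromethanesulfonamide) (cat.), toluene, −20 °C; aq. HCl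
Reagents that add atoms: diethylzinc, CC[Zn]CC
Why: Titanium-mediated catalytic enantioselective addition of a dialkylzinc to an aldehyde, in which the chiral bis-sulfonamide titanate should deliver ethyl 1,2 to the Re face of the enal carbonyl and so set the carbinol centre as R.

Step 2
Reactants: 2 (3R,4E)-hept-4-en-3-ol
Product: 4 ethyl (3R,4E)-3-ethylhept-4-enoate, via mixed ketene acetal 3 (not isolated)
Conditions: MeC(OEt)3 (excess), EtCO2H (cat.), 140 °C, EtOH distilled off
Reagents that add atoms: triethyl orthoacetate, CC(OCC)(OCC)OCC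
Why: Johnson–Claisen rearrangement, in which ketene acetal 3 should rearrange through a chair transition state with the carbinol ethyl group equatorial, transferring the R carbinol centre suprafacially to the new R centre (later C10) and forming the E alkene (later C11=C12).

Step 3
Reactants: 4 ethyl (3R,4E)-3-ethylhept-4-enoate
Product: 5 (3R,4E)-3-ethylhept-4-enal
Conditions: iBu2AlH, CH2Cl2, −78 °C; aq. Rochelle salt
Reagents that add atoms: none
Why: Partial reduction of an ester to the aldehyde by iBu2AlH at low temperature through a stable aluminium hemiacetal, which leaves the β-stereocentre and the alkene untouched.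

Step 4
Reactants: 5 (3R,4E)-3-ethylhept-4-enal; 6 diethyl (2-oxobutyl)phosphonate
Product: 7 (4E,7R,8E)-7-ethylundeca-4,8-dien-3-one
Conditions: LiCl, iPr2NEt, MeCN, 0 °C to rt
Reagents that add atoms: none
Why: Horner–Wadsworth–Emmons olefination with a β-ketophosphonate under mild LiCl/amine conditions, which should give the E enone without touching the remote stereocentre.

Step 5
Reactants: 7 (4E,7R,8E)-7-ethylundeca-4,8-dien-3-one
Product: 8 (5S,7R,8E)-7-ethyl-5-methylundec-8-en-3-one
Conditions: MeMgBr, CuBr·SMe2 (5 mol %), (S)-1-[(R)-2-(diphenylphosphino)ferrocenyl]ethyldicyclohexylphosphine ((S,R)-Josiphos, 6 mol %), tBuOMe, −75 °C; aq. NH4Cl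
Reagents that add atoms: methylmagnesium bromide, C[Mg]Br
Why: Copper-catalysed asymmetric conjugate addition of a Grignard reagent to a linear enone, in which the chiral copper–diphosphine complex should deliver methyl to the Si face of the β-carbon under catalyst control and set the 5S centre (later C8), the isolated alkene being inert.

Step 6
Reactants: 8 (5S,7R,8E)-7-ethyl-5-methylundec-8-en-3-one; 9 cyclopropyldiphenylsulfonium tetrafluoroborate
Product: 11 2-ethyl-2-[(2S,4R,5E)-4-ethyl-2-methyloct-5-en-1-yl]cyclobutan-1-one (both C2 epimers), via oxaspiropentane 10 (not isolated)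
Conditions: KOH (powder), DMSO, 25 °C; then 1 M aq. HBF4, Et2O
Reagents that add atoms: none
Why: Cyclobutanone spiroannulation with a sulfonium cyclopropylide, in which the ylide adds to the ketone and closes to oxaspiropentane 10, whose acid-induced 1,2-shift of a cyclopropane bond to the tertiary cationic carbon gives the 2,2-disubstituted cyclobutanone; the quaternary centre forms without control, which is harmless because step 11 erases it.

Step 7
Reactants: 11 2-ethyl-2-[(2S,4R,5E)-4-ethyl-2-methyloct-5-en-1-yl]cyclobutan-1-one; 12 (2R)-1-amino-2-(methoxymethyl)pyrrolidine (RAMP)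
Product: 13 (2R)-N-{2-ethyl-2-[(2S,4R,5E)-4-ethyl-2-methyloct-5-en-1-yl]cyclobutylidene}-2-(methoxymethyl)pyrrolidin-1-amine
Conditions: cyclohexane, TsOH (cat.), reflux, water separator
Reagents that add atoms: none
Why: Condensation of a strained, electrophilic ketone with the chiral hydrazine to the hydrazone, whose amino group should lie anti to the quaternary carbon.

Step 8
Reactants: 13 (2R)-N-{2-ethyl-2-[(2S,4R,5E)-4-ethyl-2-methyloct-5-en-1-yl]cyclobutylidene}-2-(methoxymethyl)pyrrolidin-1-amine
Product: 15 (2R)-N-{(4S)-2,4-diethyl-2-[(2S,4R,5E)-4-ethyl-2-methyloct-5-en-1-yl]cyclobutylidene}-2-(methoxymethyl)pyrrolidin-1-amine, via lithium azaenolate 14 (not isolated)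
Conditions: LiN(iPr)2, THF, 0 °C; then EtI, −100 °C to rt
Reagents that add atoms: iodoethane, CCI
Why: Enders RAMP-hydrazone alkylation, in which deprotonation at the only α-CH2 gives a chelated lithium azaenolate with one face shielded by the methoxymethylpyrrolidine unit, so that iodoethane should enter under auxiliary control and set the 4S centre (later C4) whatever the configuration at C2.

Step 9
Reactants: 15 (2R)-N-{(4S)-2,4-diethyl-2-[(2S,4R,5E)-4-ethyl-2-methyloct-5-en-1-yl]cyclobutylidene}-2-(methoxymethyl)pyrrolidin-1-amine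
Product: 16 (4S)-2,4-diethyl-2-[(2S,4R,5E)-4-ethyl-2-methyloct-5-en-1-yl]cyclobutan-1-one
Conditions: sat. aq. oxalic acid, Et2O, rt
Reagents that add atoms: water, O
Why: Mild two-phase hydrolysis of the hydrazone with oxalic acid, conditions that do not epimerise α-centres and spare the alkene, should release the ketone and the auxiliary as its oxalate.

Step 10
Reactants: 16 (4S)-2,4-diethyl-2-[(2S,4R,5E)-4-ethyl-2-methyloct-5-en-1-yl]cyclobutan-1-one
Product: 17 (4S)-2,4-diethyl-2-[(2S,4R,5E)-4-ethyl-2-methyloct-5-en-1-yl]cyclobutan-1-ol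
Conditions: NaBH4, MeOH, −20 °C
Reagents that add atoms: none
Why: Borohydride reduction of the cyclobutanone, faster than enolisation so that the α-centre is kept; the carbinol centre forms as a mixture, which is harmless because it becomes sp2 in step 11.

Step 11
Reactants: 17 (4S)-2,4-diethyl-2-[(2S,4R,5E)-4-ethyl-2-methyloct-5-en-1-yl]cyclobutan-1-ol
Product: 19 (4S)-4,6-diethyl-6-[(2S,4R,5E)-4-ethyl-2-methyloct-5-en-1-yl]-1,2-dioxan-3-ol (both C6 epimers as anomeric mixtures), via γ-hydroperoxy aldehyde 18 (not isolated)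
Conditions: Co(acac)2 (cat.), O2 (1 atm), toluene, rt
Reagents that add atoms: dioxygen, O=O
Why: Cobalt-catalysed aerobic oxidative ring expansion of a secondary cyclobutanol, a known route to 1,2-dioxan-3-ols: divalent cobalt and O2 give a trivalent cobalt alkoxide of 17, whose homolysis to the cyclobutoxy radical is followed by strain-driven β-scission of the C3–C6 bond, so that C3 becomes an aldehyde and C6 a tertiary radical. This radical captures O2, the peroxyl radical is reduced to hydroperoxide 18, and the OOH oxygen adds to the aldehyde carbonyl in a 6-exo-trig closure, which turns the four-membered carbocycle into the six-membered O1–O2–C3–C4–C5–C6 ring. The step needs scission on the C6 side and not on the C4 side, which the tertiary against secondary nature of the departing radical should secure, and it needs O2 capture to outrun 6-exo addition of the C6 radical to the C11=C12 alkene, which the near diffusion-limited reaction with dissolved O2 should secure. Because C3 and C6 both pass through sp2 carbons, every diastereomer of 17 converges on one intermediate, and C4, a bystander, keeps its configuration. C6 is re-formed by attack of O2 on an open-chain planar radical with no controlling element, so both C6 epimers are expected in similar amounts; the hemiperacetal centre C3 forms as an anomeric mixture and is reset in step 13.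

Step 12
Reactants: 19 (4S)-4,6-diethyl-6-[(2S,4R,5E)-4-ethyl-2-methyloct-5-en-1-yl]-1,2-dioxan-3-ol
Product: 20 (4S)-4,6-diethyl-6-[(2S,4R,5E)-4-ethyl-2-methyloct-5-en-1-yl]-1,2-dioxan-3-yl acetate
Conditions: Ac2O, pyridine, DMAP (cat.), CH2Cl2, 0 °C
Reagents that add atoms: acetic anhydride, CC(=O)OC(C)=O
Why: Acylation of the hemiperacetal hydroxyl traps the cyclic tautomer as the 3-acetoxy-1,2-dioxane, which carries the leaving group needed in step 13.

Step 13
Reactants: 20 (4S)-4,6-diethyl-6-[(2S,4R,5E)-4-ethyl-2-methyloct-5-en-1-yl]-1,2-dioxan-3-yl acetate; 21 tert-butyl[(1-methoxyethenyl)oxy]dimethylsilane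
Product: 23 methyl 2-{(3S,4S,6R)-4,6-diethyl-6-[(2S,4R,5E)-4-ethyl-2-methyloct-5-en-1-yl]-1,2-dioxan-3-yl}acetate, via peroxycarbenium ion 22 (not isolated)
Conditions: Me3SiOTf (20 mol %), CH2Cl2, −78 °C; preparative HPLC
Reagents that add atoms: none
Why: Lewis-acid-mediated substitution of a peroxyacetal acetate through a peroxycarbenium ion (Mukaiyama-type addition of a silyl ketene acetal, known for 3-acetoxy-1,2-dioxanes), in which the quaternary C6 and the pseudo-equatorial C4 ethyl group lock the half-chair and the nucleophile should add along the axial trajectory anti to the axial C4–H, giving the 3,4-cis relation (3S) for both C6 epimers; the 6R isomer 23 is separated from its 6S epimer at this stage.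

Step 14
Reactants: 23 methyl 2-{(3S,4S,6R)-4,6-diethyl-6-[(2S,4R,5E)-4-ethyl-2-methyloct-5-en-1-yl]-1,2-dioxan-3-yl}acetate
Product: 24 2-{(3S,4S,6R)-4,6-diethyl-6-[(2S,4R,5E)-4-ethyl-2-methyloct-5-en-1-yl]-1,2-dioxan-3-yl}acetic acid
Conditions: LiOH·H2O, THF/H2O, 0 °C; then 0.5 M HCl to pH 4
Reagents that add atoms: lithium hydroxide, [Li+].[OH-]
Why: Saponification of the methyl ester at 0 °C, where the carboxylate once formed should resist β-elimination of the peroxide, followed by mild acidification to the free acid.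

Compound list
1 | (2E)-pent-2-enal | CC/C=C/C=O | starting material
2 | (3R,4E)-hept-4-en-3-ol | CC/C=C/[C@H](O)CC | intermediate
3 | (3R,4E)-3-[(1-ethoxyethenyl)oxy]hept-4-ene (mixed ketene acetal) | CC/C=C/[C@H](OC(=C)OCC)CC | intermediate
4 | ethyl (3R,4E)-3-ethylhept-4-enoate | CC/C=C/[C@H](CC)CC(=O)OCC | intermediate
5 | (3R,4E)-3-ethylhept-4-enal | CC/C=C/[C@H](CC)CC=O | intermediate
6 | diethyl (2-oxobutyl)phosphonate | CCC(=O)CP(=O)(OCC)OCC | starting material
7 | (4E,7R,8E)-7-ethylundeca-4,8-dien-3-one | CC/C=C/[C@H](CC)C/C=C/C(=O)CC | intermediate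
8 | (5S,7R,8E)-7-ethyl-5-methylundec-8-en-3-one | CC/C=C/[C@H](CC)C[C@H](C)CC(=O)CC | intermediate
9 | cyclopropyldiphenylsulfonium tetrafluoroborate | C1CC1[S+](c1ccccc1)c1ccccc1.F[B-](F)(F)F | starting material
10 | 2-ethyl-2-[(2S,4R,5E)-4-ethyl-2-methyloct-5-en-1-yl]-1-oxaspiro[2.2]pentane (both C2 epimers) | CC/C=C/[C@H](CC)C[C@H](C)CC1(CC)OC12CC2 | intermediate
11 | 2-ethyl-2-[(2S,4R,5E)-4-ethyl-2-methyloct-5-en-1-yl]cyclobutan-1-one (both C2 epimers) | CC/C=C/[C@H](CC)C[C@H](C)CC1(CC)CCC1=O | intermediate
12 | (2R)-1-amino-2-(methoxymethyl)pyrrolidine (RAMP) | COC[C@H]1CCCN1N | starting material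
13 | (2R)-N-{2-ethyl-2-[(2S,4R,5E)-4-ethyl-2-methyloct-5-en-1-yl]cyclobutylidene}-2-(methoxymethyl)pyrrolidin-1-amine | CC/C=C/[C@H](CC)C[C@H](C)CC1(CC)CCC1=NN2CCC[C@@H]2COC | intermediate
14 | lithium {4-ethyl-4-[(2S,4R,5E)-4-ethyl-2-methyloct-5-en-1-yl]cyclobut-1-en-1-yl}[(2R)-2-(methoxymethyl)pyrrolidin-1-yl]azanide (azaenolate) | CC/C=C/[C@H](CC)C[C@H](C)CC1(CC)CC=C1N([Li])N2CCC[C@@H]2COC | intermediate
15 | (2R)-N-{(4S)-2,4-diethyl-2-[(2S,4R,5E)-4-ethyl-2-methyloct-5-en-1-yl]cyclobutylidene}-2-(methoxymethyl)pyrrolidin-1-amine | CC/C=C/[C@H](CC)C[C@H](C)CC1(CC)C[C@H](CC)C1=NN2CCC[C@@H]2COC | intermediate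
16 | (4S)-2,4-diethyl-2-[(2S,4R,5E)-4-ethyl-2-methyloct-5-en-1-yl]cyclobutan-1-one (both C2 epimers) | CC/C=C/[C@H](CC)C[C@H](C)CC1(CC)C[C@H](CC)C1=O | intermediate
17 | (4S)-2,4-diethyl-2-[(2S,4R,5E)-4-ethyl-2-methyloct-5-en-1-yl]cyclobutan-1-ol (mixture at C1 and C2) | CC/C=C/[C@H](CC)C[C@H](C)CC1(CC)C[C@H](CC)C1O | intermediate
18 | (2S,6S,8R,9E)-2,4,8-triethyl-4-hydroperoxy-6-methyldodec-9-enal (both C4 epimers) | CC/C=C/[C@H](CC)C[C@H](C)CC(CC)(OO)C[C@H](CC)C=O | intermediate
19 | (4S)-4,6-diethyl-6-[(2S,4R,5E)-4-ethyl-2-methyloct-5-en-1-yl]-1,2-dioxan-3-ol (mixture at C3 and C6) | CC/C=C/[C@H](CC)C[C@H](C)CC1(CC)C[C@H](CC)C(O)OO1 | intermediate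
20 | (4S)-4,6-diethyl-6-[(2S,4R,5E)-4-ethyl-2-methyloct-5-en-1-yl]-1,2-dioxan-3-yl acetate (mixture at C3 and C6) | CC/C=C/[C@H](CC)C[C@H](C)CC1(CC)C[C@H](CC)C(OC(C)=O)OO1 | intermediate
21 | tert-butyl[(1-methoxyethenyl)oxy]dimethylsilane | C=C(OC)O[Si](C)(C)C(C)(C)C | starting material
22 | (4S)-4,6-diethyl-6-[(2S,4R,5E)-4-ethyl-2-methyloct-5-en-1-yl]-1,2-dioxan-3-ylium (peroxycarbenium ion, both C6 epimers) | CC/C=C/[C@H](CC)C[C@H](C)CC1(CC)C[C@H](CC)C=[O+]O1 | intermediate
23 | methyl 2-{(3S,4S,6R)-4,6-diethyl-6-[(2S,4R,5E)-4-ethyl-2-methyloct-5-en-1-yl]-1,2-dioxan-3-yl}acetate | CC/C=C/[C@H](CC)C[C@H](C)C[C@]1(CC)C[C@H](CC)[C@H](CC(=O)OC)OO1 | intermediate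
24 | 2-{(3S,4S,6R)-4,6-diethyl-6-[(2S,4R,5E)-4-ethyl-2-methyloct-5-en-1-yl]-1,2-dioxan-3-yl}acetic acid | CC/C=C/[C@H](CC)C[C@H](C)C[C@]1(CC)C[C@H](CC)[C@H](CC(=O)O)OO1 | target

Total step count: 14. Longest linear sequence: 14 steps, from 1 to 24; compounds 6, 9, 12 and 21 are bought.

Steps most likely to fail

Step 11. The alkoxy radical may cleave the C3–C4 bond in place of C3–C6, the carbinol may simply be oxidised to the cyclobutanone, the C6 radical may be caught by the chain alkene, and no facial control at C6 is expected in any case. The fallback sets out from cyclobutanone 16 and comes back at dioxanol 19. Baeyer–Villiger oxidation with aqueous H2O2 in (CF3)2CHOH, in which the fully substituted C6 migrates, would give the γ-lactone (3S)-3,5-diethyl-5-[(2S,4R,5E)-4-ethyl-2-methyloct-5-en-1-yl]oxolan-2-one F1. Reduction with iBu2AlH at −78 °C would give the lactol (3S)-3,5-diethyl-5-[(2S,4R,5E)-4-ethyl-2-methyloct-5-en-1-yl]oxolan-2-ol F2. Anhydrous H2O2 in Et2O with catalytic H2SO4 would then exchange the tertiary C6–O bond for C6–OOH through the tertiary cation (acid perhydrolysis of a tertiary alcohol), and the hydroperoxide would close on the aldehyde to 19. Here a five-membered lactol grows by one oxygen in place of the cyclobutanol growing by two, and C6 is again formed without control.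

Step 13. Facial selectivity at C3 may be poor, or the Lewis acid may ionise the tertiary C6–O bond. The fallback sets out from 19 and comes back at 23. Wittig olefination of the open aldehyde tautomer of 19 with methyl (triphenylphosphoranylidene)acetate (CH2Cl2, rt) would give the γ-hydroperoxy enoate methyl (2E,4S,8S,10R,11E)-4,6,10-triethyl-6-hydroperoxy-8-methyltetradeca-2,11-dienoate F3. Et2NH in CF3CH2OH would then close the ring by 6-exo-trig peroxy-Michael addition of the hydroperoxide to C3, with C3 set from C4 in a chair transition state. The C3 and C6 isomers would be separated by preparative HPLC to give 23.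

Step 8. Deprotonation of the hindered four-membered hydrazone may be sluggish, or auxiliary control over the incoming ethyl group may be incomplete. The fallback sets out from 11 and comes back at 17. Direct ethylation of the ketone enolate (LiN(iPr)2, THF, −78 °C; EtI) would give 2,4-diethyl-2-[(2S,4R,5E)-4-ethyl-2-methyloct-5-en-1-yl]cyclobutan-1-one F4 as a mixture at C4. Asymmetric hydrogenation under dynamic kinetic resolution (the matched-ligand complex RuCl2(xylbinap)(daipen) in the antipode that leads to the 4S alcohol, KOtBu, H2, iPrOH) would follow: the base equilibrates C4 through the enolate while the catalyst reduces only the 4S ketone, and the chain alkene is inert to this carbonyl-selective catalyst. This would give 17 directly.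

Further compounds
F1 | step 11 | (3S)-3,5-diethyl-5-[(2S,4R,5E)-4-ethyl-2-methyloct-5-en-1-yl]oxolan-2-one (both C5 epimers) | CC/C=C/[C@H](CC)C[C@H](C)CC1(CC)C[C@H](CC)C(=O)O1
F2 | step 11 | (3S)-3,5-diethyl-5-[(2S,4R,5E)-4-ethyl-2-methyloct-5-en-1-yl]oxolan-2-ol (mixture at C2 and C5) | CC/C=C/[C@H](CC)C[C@H](C)CC1(CC)C[C@H](CC)C(O)O1
F3 | step 13 | methyl (2E,4S,8S,10R,11E)-4,6,10-triethyl-6-hydroperoxy-8-methyltetradeca-2,11-dienoate (both C6 epimers) | CC/C=C/[C@H](CC)C[C@H](C)CC(CC)(OO)C[C@H](CC)/C=C/C(=O)OC
F4 | step 8 | 2,4-diethyl-2-[(2S,4R,5E)-4-ethyl-2-methyloct-5-en-1-yl]cyclobutan-1-one (mixture at C2 and C4) | CC/C=C/[C@H](CC)C[C@H](C)CC1(CC)CC(CC)C1=O
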